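The 2,2-dimethylpyran ring is disconnected at both of its bonds to ring B (pyran O–C2′ and pyran C4″–C3′), giving a 2′,3′-aryne and 3-methylbut-2-enal. In one operation the aryne takes up the aldehyde oxygen at C2′ and the aldehyde carbon at C3′ ([2+2], benzoxete opening, oxa-6π closure), so the pyran is the last ring made. The step exploits the oxygen on C4′, next to C3′: it polarises the aryne so that the oxygen adds at C2′. The precursor is the (3R)-5,7-dimethoxyisoflavan bearing 2′-OTf, 3′-SiMe3 and 4′-OBn, built by chromanone α-arylation, dehydration and iridium-catalysed asymmetric hydrogenation; C8 formylation and BCl3 unmasking complete the route.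

Key step: step 9

Remark: isoflavan numbering is used (ring A C5–C8, ring B C1′–C6′); compounds 1, 5 and 12 are taken as commercial.
Remark: in step 6 the ligand antipode that gives the 3R product is assumed to follow the facial preference known for 3-aryl-2H-chromenes.

Step 1
Reactants: 1 3-(benzyloxy)phenol
Product: 2 3-(benzyloxy)phenyl N,N-diethylcarbamate
Conditions: ClC(O)NEt2, K2CO3, MeCN, 80 °C
Reagents that add atoms: N,N-diethylcarbamoyl chloride, CCN(CC)C(=O)Cl
Why: O-carbamoylation of the phenoxide (acyl substitution) installs a base-stable protecting group that also serves as the directing group for the metalation in step 3.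

Step 2
Reactants: 2 3-(benzyloxy)phenyl N,N-diethylcarbamate
Product: 3 5-(benzyloxy)-2-bromophenyl N,N-diethylcarbamate
Conditions: NBS, MeCN, 0 °C → rt
Reagents that add atoms: N-bromosuccinimide, O=C1CCC(=O)N1Br
Why: electrophilic aromatic bromination should occur para to the benzyloxy group, the strongest donor, at the position ortho to the weakly donating carbamate, as in brominations of O-acylated 3-alkoxyphenols.

Step 3
Reactants: 3 5-(benzyloxy)-2-bromophenyl N,N-diethylcarbamate
Product: 4 3-(benzyloxy)-6-bromo-2-(trimethylsilyl)phenyl N,N-diethylcarbamate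
Conditions: LDA, TMSCl (in situ quench), THF, −78 °C
Reagents that add atoms: chlorotrimethylsilane, C[Si](C)(C)Cl
Why: directed ortho-metalation with a lithium amide, which does not exchange the bromide, removes the proton flanked by the carbamate and benzyloxy groups, and the aryllithium is silylated at once by the TMSCl present, which also forestalls anionic Fries rearrangement.

Step 4
Reactants: 4 3-(benzyloxy)-6-bromo-2-(trimethylsilyl)phenyl N,N-diethylcarbamate; 5 5,7-dimethoxychroman-4-one
Product: 6 rac-3-(benzyloxy)-6-(5,7-dimethoxy-4-oxochroman-3-yl)-2-(trimethylsilyl)phenyl N,N-diethylcarbamate (isoflavanone)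
Conditions: Pd2(dba)3 (cat.), XPhos (cat.), NaOt-Bu, toluene, 80 °C
Reagents that add atoms: none
Why: Pd-catalysed α-arylation of the ketone enolate joins C3 to C1′; the product is mono-arylated and racemic, which is of no consequence because C3 becomes sp2 in step 5.

Step 5
Reactants: 6 rac-isoflavanone
Product: 8 3-(benzyloxy)-6-(5,7-dimethoxy-2H-chromen-3-yl)-2-(trimethylsilyl)phenyl N,N-diethylcarbamate (isoflav-3-ene), via isoflavan-4-ol 7 (not isolated)
Conditions: NaBH4, THF–MeOH, 0 °C → rt; work-up; crude 7, PPTS (cat.), toluene, 70 °C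
Reagents that add atoms: none
Why: hydride reduction of the ketone and mild acid-catalysed E1 dehydration of the resulting 2,4,6-trioxygenated benzylic alcohol should give the conjugated isoflav-3-ene, erasing the C3 and C4 stereocentres.

Step 6
Reactants: 8 isoflav-3-ene
Product: 9 3-(benzyloxy)-6-[(3R)-5,7-dimethoxychroman-3-yl]-2-(trimethylsilyl)phenyl N,N-diethylcarbamate
Conditions: H2 (50 bar), [Ir(cod)(L*)]BArF (1–2 mol %, L* = chiral phosphine–oxazoline), CH2Cl2, rt
Reagents that add atoms: none
Why: iridium–P,N-catalysed asymmetric hydrogenation of the trisubstituted cyclic styrene, a reaction established for 3-aryl-2H-chromenes, sets C3 by catalyst-controlled delivery of H2 to one face of the C3=C4 bond, the ligand antipode being chosen to give R.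

Step 7
Reactants: 9 (3R)-isoflavan carbamate
Product: 10 3-(benzyloxy)-6-[(3R)-5,7-dimethoxychroman-3-yl]-2-(trimethylsilyl)phenol
Conditions: LiAlH4, THF, 65 °C; Rochelle salt work-up
Reagents that add atoms: none
Why: hydride reduction cleaves the aryl N,N-diethylcarbamate to the phenol without touching the aryl–silicon bond, the benzyl ether or the C3 stereocentre.

Step 8
Reactants: 10 (3R)-2′-hydroxy-3′-silyl isoflavan
Product: 11 3-(benzyloxy)-6-[(3R)-5,7-dimethoxychroman-3-yl]-2-(trimethylsilyl)phenyl trifluoromethanesulfonate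
Conditions: Tf2O, pyridine, CH2Cl2, −20 → 0 °C
Reagents that add atoms: trifluoromethanesulfonic anhydride, O=S(=O)(OS(=O)(=O)C(F)(F)F)C(F)(F)F
Why: O-sulfonylation of the hindered phenol gives the o-silylaryl triflate aryne precursor, the electron-rich A ring being left alone at low temperature in the presence of pyridine.

Step 9
Reactants: 11 (3R)-o-silylaryl triflate; 12 3-methylbut-2-enal
Product: 16 (3R)-3-[5-(benzyloxy)-2,2-dimethyl-2H-chromen-8-yl]-5,7-dimethoxychroman, via 2′,3′-aryne 13 (not isolated), via benzoxete 14 (not isolated), via o-quinone methide 15 (not isolated)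
Conditions: CsF (3 equiv), 12 (5 equiv), MeCN, rt → 50 °C
Reagents that add atoms: none
Why: Fluoride attacks silicon and expels triflate to give the 2′,3′-aryne 13, whose C4′ benzyloxy group (inductive withdrawal, aryne distortion) makes C2′ the electrophilic terminus, so the carbonyl oxygen of the enal adds at C2′ and the C3′ aryl anion closes onto the carbonyl carbon to give benzoxete 14. Benzoxete 14 opens by a thermal 4π-electrocyclic (retro-[2+2]) process to the vinyl o-quinone methide 15, and the pyran ring then closes by a disrotatory oxa-6π-electrocyclisation that forms the O–C(CH3)2 bond and restores aromaticity. The closest known reaction type is the annulation of arynes with α,β-unsaturated aldehydes to 2H-chromenes, and the expected orientation parallels that of 3-alkoxyarynes with formamides and aldehydes. No stereocentre is created, since the sp3 pyran carbon carries two methyl groups, and the remote C3 centre is untouched. The step needs regioselectivity (O at C2′, C at C3′) and intermolecular capture by the enal before the aryne reacts otherwise; the first should be secured by the C4′ alkoxy group, the second by the excess of unhindered enal over the weakly nucleophilic ether oxygens and the fully protected, aldehyde-free A ring.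

Step 10
Reactants: 16 (3R)-chromene
Product: 17 (3R)-3-[5-(benzyloxy)-2,2-dimethyl-2H-chromen-8-yl]-5,7-dimethoxychroman-8-carbaldehyde
Conditions: POCl3, DMF, 0 °C → rt; then aq. NaOAc
Reagents that add atoms: N,N-dimethylformamide, CN(C)C=O; water, O
Why: Vilsmeier–Haack formylation should attack the most electron-rich ring, the phloroglucinol-type A ring, at C8, which is flanked by one methoxy group and the tied-back ring oxygen whereas C6 lies between two methoxy groups, in line with the C8 preference of electrophilic substitution in 5,7-dialkoxyflavans.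

Step 11
Reactants: 17 (3R)-8-formyl chromene
Product: 18 (3R)-7-hydroxy-3-(5-hydroxy-2,2-dimethyl-2H-chromen-8-yl)-5-methoxychroman-8-carbaldehyde (target)
Conditions: BCl3 (4 equiv), pentamethylbenzene (3 equiv), CH2Cl2, −78 → 0 °C; then MeOH, aq. NaHCO3
Reagents that add atoms: none
Why: Lewis-acid ether cleavage by BCl3 should remove the aryl benzyl ether at low temperature (benzyl cation trapped by pentamethylbenzene) and, through a six-membered chelate with the C8 formyl group, only the ortho C7 methyl ether, leaving the non-chelated C5 methoxy group, the chromene and C3 unchanged.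

Compound list
1 | 3-(benzyloxy)phenol | Oc1cccc(OCc2ccccc2)c1 | starting material
2 | 3-(benzyloxy)phenyl N,N-diethylcarbamate | CCN(CC)C(=O)Oc1cccc(OCc2ccccc2)c1 | intermediate
3 | 5-(benzyloxy)-2-bromophenyl N,N-diethylcarbamate | CCN(CC)C(=O)Oc1cc(OCc2ccccc2)ccc1Br | intermediate
4 | 3-(benzyloxy)-6-bromo-2-(trimethylsilyl)phenyl N,N-diethylcarbamate | CCN(CC)C(=O)Oc1c(Br)ccc(OCc2ccccc2)c1[Si](C)(C)C | intermediate
5 | 5,7-dimethoxychroman-4-one | COc1cc(OC)cc2c1C(=O)CCO2 | starting material
6 | rac-3-(benzyloxy)-6-(5,7-dimethoxy-4-oxochroman-3-yl)-2-(trimethylsilyl)phenyl N,N-diethylcarbamate | COc1cc(OC)cc2c1C(=O)C(c1ccc(OCc3ccccc3)c([Si](C)(C)C)c1OC(=O)N(CC)CC)CO2 | intermediate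
7 | 3-(benzyloxy)-6-(4-hydroxy-5,7-dimethoxychroman-3-yl)-2-(trimethylsilyl)phenyl N,N-diethylcarbamate (racemic, cis/trans mixture) | COc1cc(OC)cc2c1C(O)C(c1ccc(OCc3ccccc3)c([Si](C)(C)C)c1OC(=O)N(CC)CC)CO2 | intermediate
8 | 3-(benzyloxy)-6-(5,7-dimethoxy-2H-chromen-3-yl)-2-(trimethylsilyl)phenyl N,N-diethylcarbamate | COc1cc(OC)cc2c1C=C(c1ccc(OCc3ccccc3)c([Si](C)(C)C)c1OC(=O)N(CC)CC)CO2 | intermediate
9 | 3-(benzyloxy)-6-[(3R)-5,7-dimethoxychroman-3-yl]-2-(trimethylsilyl)phenyl N,N-diethylcarbamate | COc1cc(OC)cc2c1C[C@H](c1ccc(OCc3ccccc3)c([Si](C)(C)C)c1OC(=O)N(CC)CC)CO2 | intermediate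
10 | 3-(benzyloxy)-6-[(3R)-5,7-dimethoxychroman-3-yl]-2-(trimethylsilyl)phenol | COc1cc(OC)cc2c1C[C@H](c1ccc(OCc3ccccc3)c([Si](C)(C)C)c1O)CO2 | intermediate
11 | 3-(benzyloxy)-6-[(3R)-5,7-dimethoxychroman-3-yl]-2-(trimethylsilyl)phenyl trifluoromethanesulfonate | COc1cc(OC)cc2c1C[C@H](c1ccc(OCc3ccccc3)c([Si](C)(C)C)c1OS(=O)(=O)C(F)(F)F)CO2 | intermediate
12 | 3-methylbut-2-enal | CC(C)=CC=O | starting material
13 | (3R)-3-[4-(benzyloxy)-2,3-didehydrophenyl]-5,7-dimethoxychroman (2′,3′-aryne) | COc1cc(OC)cc2c1C[C@H](C1=CC=C(OCc3ccccc3)C#C1)CO2 | intermediate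
14 | benzoxete from 13 and 12 (ring O on C2′, CH(CH=CMe2) on C3′) | COc1cc(OC)cc2c1C[C@H](c1ccc(OCc3ccccc3)c3c1OC3C=C(C)C)CO2 | intermediate
15 | o-quinone methide (C2′=O, C3′=CH–CH=CMe2) | COc1cc(OC)cc2c1C[C@H](C1=CC=C(OCc3ccccc3)C(=CC=C(C)C)C1=O)CO2 | intermediate
16 | (3R)-3-[5-(benzyloxy)-2,2-dimethyl-2H-chromen-8-yl]-5,7-dimethoxychroman | COc1cc(OC)cc2c1C[C@H](c1ccc(OCc3ccccc3)c3c1OC(C)(C)C=C3)CO2 | intermediate
17 | (3R)-3-[5-(benzyloxy)-2,2-dimethyl-2H-chromen-8-yl]-5,7-dimethoxychroman-8-carbaldehyde | COc1cc(OC)c(C=O)c2c1C[C@H](c1ccc(OCc3ccccc3)c3c1OC(C)(C)C=C3)CO2 | intermediate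
18 | (3R)-7-hydroxy-3-(5-hydroxy-2,2-dimethyl-2H-chromen-8-yl)-5-methoxychroman-8-carbaldehyde | COc1cc(O)c(C=O)c2c1C[C@H](c1ccc(O)c3c1OC(C)(C)C=C3)CO2 | target

Total step count: 11. Longest linear sequence: 11 steps (1 → 18); compounds 5 and 12 enter at steps 4 and 9.

Steps most likely to fail

Step 9. The enal oxygen may add to the aryne at C3′ instead of C2′ because the bulky C1′ substituent shields C2′, or the aryne may be consumed by fluoride, by the chroman oxygen or by self-reaction before the enal captures it. The fallback sets out from 10 and returns at 16. Ipso-protodesilylation of 10 (TFA, CH2Cl2, 0 °C) gives (3R)-3-[4-(benzyloxy)-2-hydroxyphenyl]-5,7-dimethoxychroman F1. O-Alkylation with 3-chloro-3-methylbut-1-yne (K2CO3, KI, CuI cat., acetone, 60 °C) gives the propargyl ether (3R)-3-[4-(benzyloxy)-2-(2-methylbut-3-yn-2-yloxy)phenyl]-5,7-dimethoxychroman F2. Heating F2 (N,N-diethylaniline, 180 °C) should trigger aromatic Claisen rearrangement to C3′, the only free ortho position, then [1,5]-hydrogen shift and oxa-6π closure to 16.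

Step 10. Discrimination between C8 and C6 in the electrophilic attack may be incomplete, or the chloroiminium ion may attack the electron-rich chromene ring. The fallback sets out from 16 and returns at 17. Bromination with NBS (1 equiv, CH2Cl2, −78 °C), a bulkier electrophile with an established C8 preference in 5,7-dialkoxyflavans, should give (3R)-3-[5-(benzyloxy)-2,2-dimethyl-2H-chromen-8-yl]-8-bromo-5,7-dimethoxychroman F3, at which stage any positional isomer can be removed. Bromine–lithium exchange (n-BuLi, THF, −78 °C) and quenching with DMF then give 17.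

Step 6. Facial discrimination may be poor with the ortho-substituted, twisted 3-aryl group, or the electron-rich chromene may isomerise or dimerise under the acidic iridium hydride. The fallback sets out from 6 and returns at 9. Noyori–Ikariya transfer hydrogenation of racemic 6 with RuCl[(R,R)-TsDPEN](p-cymene) and HCO2H/Et3N, under dynamic kinetic resolution (C3 epimerises through the enol), should give the cis alcohol 3-(benzyloxy)-6-[(3R,4R)-4-hydroxy-5,7-dimethoxychroman-3-yl]-2-(trimethylsilyl)phenyl N,N-diethylcarbamate F4. Ionic deoxygenation (excess Et3SiH, BF3·OEt2, CH2Cl2, −78 → −20 °C) removes the C4 hydroxyl and gives 9.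

Further compounds
F1 | step 9 | (3R)-3-[4-(benzyloxy)-2-hydroxyphenyl]-5,7-dimethoxychroman | COc1cc(OC)cc2c1C[C@H](c1ccc(OCc3ccccc3)cc1O)CO2
F2 | step 9 | (3R)-3-[4-(benzyloxy)-2-(2-methylbut-3-yn-2-yloxy)phenyl]-5,7-dimethoxychroman | COc1cc(OC)cc2c1C[C@H](c1ccc(OCc3ccccc3)cc1OC(C)(C)C#C)CO2
F3 | step 10 | (3R)-3-[5-(benzyloxy)-2,2-dimethyl-2H-chromen-8-yl]-8-bromo-5,7-dimethoxychroman | COc1cc(OC)c(Br)c2c1C[C@H](c1ccc(OCc3ccccc3)c3c1OC(C)(C)C=C3)CO2
F4 | step 6 | 3-(benzyloxy)-6-[(3R,4R)-4-hydroxy-5,7-dimethoxychroman-3-yl]-2-(trimethylsilyl)phenyl N,N-diethylcarbamate | COc1cc(OC)cc2c1[C@H](O)[C@H](c1ccc(OCc3ccccc3)c([Si](C)(C)C)c1OC(=O)N(CC)CC)CO2
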